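**Retrosynthetic overview**
1. Ring C (the pyranone) is formed last, by 6-endo-dig closure of a 2-hydroxyaryl ynone; rings A and B are bought as arenes.
2. That phenol is unmasked from a symmetric 4-benzyloxy-2,3,5,6-tetramethoxyphenyl ynone, in which either ortho-OMe gives the same product.
3. The ynone comes from a C(=O)–C(sp) bond between the A-ring aldehyde carbon, made nucleophilic as its NHC Breslow intermediate, and the electrophilic alkynyl carbon of an alkynyl(phenyl)iodonium salt.
4. The aldehyde comes from O-benzylsyringaldehyde by double ortho-bromination and double Cu-catalysed methoxylation; the iodonium salt comes from 4-ethynylanisole and Koser's reagent.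

Assumption: the target has no stereocentre and no stereogenic double bond, so it is one achiral compound and needs no stereocontrol; 1 is bought as the catalogue compound O-benzylsyringaldehyde.

**Step 1**
Reactants: 1 4-(benzyloxy)-3,5-dimethoxybenzaldehyde
Product: 2 4-(benzyloxy)-2,6-dibromo-3,5-dimethoxybenzaldehyde
Conditions: NBS (2.4 equiv), MeCN, 60 °C, dark
Reagents that add atoms: N-bromosuccinimide, O=C1CCC(=O)N1Br
Why: Electrophilic aromatic bromination, in which the only free ring positions (C2 and C6) are each ortho and para to a methoxy group, so two successive brominations give the symmetric dibromide while the polar solvent and darkness suppress radical bromination of the benzyl CH2.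

**Step 2**
Reactants: 2 4-(benzyloxy)-2,6-dibromo-3,5-dimethoxybenzaldehyde
Product: 3 4-(benzyloxy)-2,3,5,6-tetramethoxybenzaldehyde
Conditions: NaOMe (6 equiv), CuBr (20 mol %), DMF/MeOH, 100 °C
Reagents that add atoms: sodium methoxide, [Na+].[O-]C
Why: Ullmann-type Cu(I)-catalysed methoxylation of aryl bromides, helped at both C–Br bonds by the ortho formyl group, replaces both bromides while the benzyl ether is inert to methoxide.

**Step 3**
Reactants: 4 1-ethynyl-4-methoxybenzene
Product: 5 [(4-methoxyphenyl)ethynyl](phenyl)iodonium tosylate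
Conditions: PhI(OH)OTs (1.0 equiv), CHCl3, 4 Å MS, 40 °C; precipitate with Et2O, use at once
Reagents that add atoms: [hydroxy(tosyloxy)iodo]benzene (Koser's reagent), Cc1ccc(cc1)S(=O)(=O)OI(O)c1ccccc1
Why: Koser alkynyliodonium synthesis, in which the terminal aryl alkyne exchanges onto iodine(III) with loss of water to give the alkynyl(phenyl)iodonium tosylate as a precipitate.

**Step 4**
Reactants: 3 4-(benzyloxy)-2,3,5,6-tetramethoxybenzaldehyde; 5 [(4-methoxyphenyl)ethynyl](phenyl)iodonium tosylate (1.3 equiv)
Product: 6 1-[4-(benzyloxy)-2,3,5,6-tetramethoxyphenyl]-3-(4-methoxyphenyl)prop-2-yn-1-one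
Conditions: 2-phenyl-6,7-dihydro-5H-pyrrolo[2,1-c][1,2,4]triazol-2-ium BF4 (20 mol %), TMEDA (1.5 equiv), PhMe, −40 → 0 °C
Reagents that add atoms: none
Why: Proposed new method: the free carbene adds to the aldehyde and proton transfer gives the Breslow intermediate (an acyl anion equivalent), whose nucleophilic carbon substitutes the electrophilic acetylenic carbon of 5 with loss of PhI before the carbene is expelled to leave the ynone, the closest known reaction type being the NHC-catalysed C–H alkynylation of (hetero)aryl aldehydes with alkynyl(aryl)iodonium salts, extended here to a di-ortho-methoxy benzaldehyde that cannot self-condense to a benzoin.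

**Step 5**
Reactants: 6 1-[4-(benzyloxy)-2,3,5,6-tetramethoxyphenyl]-3-(4-methoxyphenyl)prop-2-yn-1-one
Product: 8 7-hydroxy-4',5,6,8-tetramethoxyflavone, via dihydroxy ynone 7 (not isolated)
Conditions: BCl3 (2.3 equiv), CH2Cl2, −78 → −20 °C; H2O quench, extract; crude 7, TfOH (1.2 equiv), CH2Cl2, 0 °C → rt
Reagents that add atoms: none
Why: BCl3 cleaves the benzyl ether and, through the carbonyl chelate, one of the two equivalent ortho methyl ethers (chelation-controlled demethylation), after which TfOH promotes 6-endo-dig oxa-Michael cyclisation of the 2-hydroxyaryl ynone onto the anisyl-stabilised β-carbon to close the γ-pyrone.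

**Compound list**
1 | 4-(benzyloxy)-3,5-dimethoxybenzaldehyde (O-benzylsyringaldehyde) | O=Cc1cc(OC)c(OCc2ccccc2)c(OC)c1 | starting material
2 | 4-(benzyloxy)-2,6-dibromo-3,5-dimethoxybenzaldehyde | O=Cc1c(Br)c(OC)c(OCc2ccccc2)c(OC)c1Br | intermediate
3 | 4-(benzyloxy)-2,3,5,6-tetramethoxybenzaldehyde | O=Cc1c(OC)c(OC)c(OCc2ccccc2)c(OC)c1OC | intermediate
4 | 1-ethynyl-4-methoxybenzene (4-ethynylanisole) | C#Cc1ccc(OC)cc1 | starting material
5 | [(4-methoxyphenyl)ethynyl](phenyl)iodonium tosylate | COc1ccc(cc1)C#C[I+]c1ccccc1.Cc1ccc(cc1)S(=O)(=O)[O-] | intermediate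
6 | 1-[4-(benzyloxy)-2,3,5,6-tetramethoxyphenyl]-3-(4-methoxyphenyl)prop-2-yn-1-one | COc1ccc(cc1)C#CC(=O)c1c(OC)c(OC)c(OCc2ccccc2)c(OC)c1OC | intermediate
7 | 1-(2,4-dihydroxy-3,5,6-trimethoxyphenyl)-3-(4-methoxyphenyl)prop-2-yn-1-one (dihydroxy ynone; not isolated) | COc1ccc(cc1)C#CC(=O)c1c(O)c(OC)c(O)c(OC)c1OC | intermediate
8 | 7-hydroxy-4',5,6,8-tetramethoxyflavone = 7-hydroxy-5,6,8-trimethoxy-2-(4-methoxyphenyl)-4H-chromen-4-one | COc1ccc(-c2cc(=O)c3c(OC)c(OC)c(O)c(OC)c3o2)cc1 | target

**Total step count:** 5
**Longest linear sequence:** 4 (steps 1, 2, 4, 5); step 3 is a one-step side branch.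

**Steps most likely to fail**

Step 4. The aldehyde is electron-rich and flanked by two methoxy groups, so Breslow-intermediate formation may be slower than base- or carbene-induced decomposition of 5. The fallback sets out from 3 and comes back at 6. Alkyne 4 is deprotonated with n-BuLi (THF, −78 °C) to lithium (4-methoxyphenyl)acetylide F1. F1 adds to aldehyde 3 to give racemic 1-[4-(benzyloxy)-2,3,5,6-tetramethoxyphenyl]-3-(4-methoxyphenyl)prop-2-yn-1-ol F2. MnO2 (CH2Cl2, rt) oxidises F2 to ynone 6, which removes the stereocentre.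

Step 5. BCl3 may also cleave the second ortho-OMe or a methoxy next to the freed 4-OH, and the cyclisation could leak to the 5-exo aurone. The fallback sets out from 6 and comes back at 8. ICl (CH2Cl2, −78 °C) triggers iodonium-induced 6-endo cyclisation with loss of one ortho methyl group, giving 7-(benzyloxy)-3-iodo-5,6,8-trimethoxy-2-(4-methoxyphenyl)-4H-chromen-4-one F3. H2, Pd/C and Et3N (EtOAc/MeOH, rt) then remove the C3 iodide and the benzyl ether together to give 8.

Step 2. Hot methoxide on a 2,6-dibromobenzaldehyde risks deformylation, Cannizzaro chemistry and hydrodebromination. The fallback sets out from 2 and comes back at 3, and masks the aldehyde before the coupling. HC(OMe)3 with catalytic TsOH in MeOH gives 4-(benzyloxy)-2,6-dibromo-3,5-dimethoxybenzaldehyde dimethyl acetal F4. NaOMe/CuBr (DMF, 110 °C) on this base-stable acetal gives 4-(benzyloxy)-2,3,5,6-tetramethoxybenzaldehyde dimethyl acetal F5. Aqueous HCl in THF hydrolyses F5 to 3.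

**Further compounds**
F1 | step 4 | lithium (4-methoxyphenyl)acetylide | [Li+].[C-]#Cc1ccc(OC)cc1
F2 | step 4 | 1-[4-(benzyloxy)-2,3,5,6-tetramethoxyphenyl]-3-(4-methoxyphenyl)prop-2-yn-1-ol (racemic) | COc1ccc(cc1)C#CC(O)c1c(OC)c(OC)c(OCc2ccccc2)c(OC)c1OC
F3 | step 5 | 7-(benzyloxy)-3-iodo-5,6,8-trimethoxy-2-(4-methoxyphenyl)-4H-chromen-4-one | COc1ccc(cc1)-c1oc2c(OC)c(OCc3ccccc3)c(OC)c(OC)c2c(=O)c1I
F4 | step 2 | 4-(benzyloxy)-2,6-dibromo-3,5-dimethoxybenzaldehyde dimethyl acetal | COC(OC)c1c(Br)c(OC)c(OCc2ccccc2)c(OC)c1Br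
F5 | step 2 | 4-(benzyloxy)-2,3,5,6-tetramethoxybenzaldehyde dimethyl acetal | COC(OC)c1c(OC)c(OC)c(OCc2ccccc2)c(OC)c1OC
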